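**Retrosynthetic overview**

- The target is a trans-2-aryl-3-methyl-2,3-dihydrobenzofuran with ring A (benzo ring), ring B (3,4,5-trimethoxyphenyl on C2) and ring C (dihydrofuran). The strategy rests on three facts: ring C meets ring A at the adjacent carbons C3a (bonded to C3) and C7a (bonded to O1); C7, next to C7a, carries a methoxy group; and O1–C2–C3 is a cis aryl methyl epoxide in disguise.
- Last disconnection: the C5–propenyl bond, to a C5 aryl chloride and an (E)-propenylboronate (Suzuki–Miyaura coupling).
- Key disconnection: C3a–C3 and C7a–O1 together, by palladium/norbornene annulation of 4-chloro-1-iodo-2-methoxybenzene with the cis epoxide (inversion at C3, retention at C2, hence trans). Ring C is the only ring formed; rings A and B are bought.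
- The epoxide comes from Jacobsen–Katsuki epoxidation of the (Z)-propenyl arene, itself made by stereoretentive Suzuki–Miyaura coupling of 5-bromo-1,2,3-trimethoxybenzene with cis-propenylboronic acid.

Key step: step 3

Remark: C5 of ring A is carried through the annulation as chloride, a spectator there, so that the (E)-propenyl group is attached last with its geometry fixed by the boron reagent. The two aryl halides and the two propenylboron reagents are taken to be commercially available.

**Route**

Step 1
Reactants: 1 5-bromo-1,2,3-trimethoxybenzene; 2 (Z)-prop-1-en-1-ylboronic acid (cis-1-propenylboronic acid)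
Product: 3 1,2,3-trimethoxy-5-[(Z)-prop-1-en-1-yl]benzene
Conditions: Pd(PPh3)4 (3 mol%), K2CO3 (2 M aq), 1,4-dioxane, 80 °C, degassed
Reagents that add atoms: none
Why: Suzuki–Miyaura coupling, in which transmetalation and reductive elimination proceed with retention at the alkenyl carbon, so the Z geometry of 2 should be carried into 3; no stereocentre is formed.

Step 2
Reactants: 3 1,2,3-trimethoxy-5-[(Z)-prop-1-en-1-yl]benzene
Product: 4 (2R,3S)-2-methyl-3-(3,4,5-trimethoxyphenyl)oxirane (cis)
Conditions: (S,S)-(salen)MnCl [Jacobsen catalyst, salen = N,N'-bis(3,5-di-tert-butylsalicylidene)-1,2-cyclohexanediamine] (5 mol%), 4-phenylpyridine N-oxide (20 mol%), aq NaOCl buffered to pH 11.3, CH2Cl2, 0 °C; chromatography on Et3N-deactivated silica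
Reagents that add atoms: sodium hypochlorite, [Na+].[O-]Cl
Why: Jacobsen–Katsuki epoxidation, for which cis-disubstituted aryl alkenes are the favoured substrate class; the (S,S) catalyst is expected to deliver oxygen to the face that makes the benzylic carbon S and the methyl-bearing carbon R, the cis relationship comes from the Z alkene, and the N-oxide donor and low temperature should limit stepwise leakage to the trans epoxide.

Step 3
Reactants: 5 4-chloro-1-iodo-2-methoxybenzene; 4 (2R,3S)-2-methyl-3-(3,4,5-trimethoxyphenyl)oxirane
Product: 6 (2R,3R)-5-chloro-7-methoxy-3-methyl-2-(3,4,5-trimethoxyphenyl)-2,3-dihydro-1-benzofuran (trans)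
Conditions: Pd(OAc)2 (10 mol%), RuPhos (20 mol%), isopropyl 5-norbornene-2-carboxylate (50 mol%), Cs2CO3 (2.5 equiv), 4 (1.5 equiv), DMF, 110 °C, argon
Reagents that add atoms: none
Why: Proposed new method: zerovalent palladium should add to the C–I bond of 5, norbornene insertion and C–H palladation at the free ortho carbon (future C3a) give a divalent aryl–norbornyl palladacycle, and this soft, bulky nucleophile is expected to open 4 by backside attack at the methyl-bearing carbon to a tetravalent palladium alkoxide, from which aryl–alkyl reductive elimination forms C3a–C3; with both ortho positions then substituted, norbornene is expelled by β-carbon elimination and C–O reductive elimination from the resulting aryl palladium alkoxide forms C7a–O1. The closest known reaction type is the palladium/norbornene (Catellani-type) annulation of ortho-substituted aryl iodides with terminal epoxides to 2-substituted 2,3-dihydrobenzofurans, together with the known inversion when secondary alkyl iodides alkylate such palladacycles; opening of an internal aryl epoxide at its non-benzylic carbon is the untested part. Ring C closes as a five-membered ring by ipso C–O reductive elimination out of a six-membered oxapalladacycle, after the intermolecular C–C bond has tied the side chain to C3a. C3 is set by substrate control alone, through stereospecific inversion at the epoxide carbon, while the C2–O bond is carried over untouched, so the (2R,3S) cis epoxide should map onto the (2R,3R) trans ring. The step needs attack at CH(CH3) and not at the benzylic carbon, and no isomerisation of 4 to a ketone: the aryl-bearing carbon is the more hindered one for a metal-centred SN2 process, the 3,4,5-trimethoxyphenyl ring is only a weak net donor (two meta methoxy groups offset the para one), and the carbonate medium contains no Lewis acid. The C7 methoxy group ortho to iodine blocks the second ortho position and so prevents double alkylation, and the C–Cl bond is expected to stay inert because oxidative addition to C–I is far faster.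

Step 4
Reactants: 6 (2R,3R)-5-chloro-7-methoxy-3-methyl-2-(3,4,5-trimethoxyphenyl)-2,3-dihydro-1-benzofuran; 7 4,4,5,5-tetramethyl-2-[(E)-prop-1-en-1-yl]-1,3,2-dioxaborolane (trans-1-propenylboronic acid pinacol ester)
Product: 8 (2R,3R)-7-methoxy-3-methyl-5-[(E)-prop-1-en-1-yl]-2-(3,4,5-trimethoxyphenyl)-2,3-dihydro-1-benzofuran (target)
Conditions: Pd(OAc)2 (3 mol%), SPhos (6 mol%), K3PO4 (3 equiv), toluene/H2O 10:1, 90 °C
Reagents that add atoms: none
Why: Suzuki–Miyaura coupling of an aryl chloride, in which the electron-rich biaryl phosphine enables oxidative addition to the C5–Cl bond and the alkenyl group is transferred with retention, so the E geometry of 7 should be kept; C2 and C3 are not affected by the mild base.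

**Compound list**

1 | 5-bromo-1,2,3-trimethoxybenzene | COc1cc(Br)cc(OC)c1OC | starting material
2 | (Z)-prop-1-en-1-ylboronic acid | C/C=C\B(O)O | starting material
3 | 1,2,3-trimethoxy-5-[(Z)-prop-1-en-1-yl]benzene | C/C=C\c1cc(OC)c(OC)c(OC)c1 | intermediate
4 | (2R,3S)-2-methyl-3-(3,4,5-trimethoxyphenyl)oxirane (cis) | C[C@H]1O[C@H]1c1cc(OC)c(OC)c(OC)c1 | intermediate
5 | 4-chloro-1-iodo-2-methoxybenzene | COc1cc(Cl)ccc1I | starting material
6 | (2R,3R)-5-chloro-7-methoxy-3-methyl-2-(3,4,5-trimethoxyphenyl)-2,3-dihydro-1-benzofuran | Clc1cc(OC)c2c(c1)[C@@H](C)[C@H](c1cc(OC)c(OC)c(OC)c1)O2 | intermediate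
7 | 4,4,5,5-tetramethyl-2-[(E)-prop-1-en-1-yl]-1,3,2-dioxaborolane | C/C=C/B1OC(C)(C)C(C)(C)O1 | starting material
8 | (2R,3R)-7-methoxy-3-methyl-5-[(E)-prop-1-en-1-yl]-2-(3,4,5-trimethoxyphenyl)-2,3-dihydro-1-benzofuran | C/C=C/c1cc(OC)c2c(c1)[C@@H](C)[C@H](c1cc(OC)c(OC)c(OC)c1)O2 | target

Total step count: 4
Longest linear sequence: 4 steps (1 → 3 → 4 → 6 → 8)

**Steps most likely to fail**

1. Step 3 (the proposed new method).
What may go wrong:
- the palladacycle may attack the benzylic carbon, or fail to attack a secondary carbon at all;
- zerovalent palladium or a trace of Lewis acid may isomerise the epoxide to a ketone;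
- iodide may open the epoxide first, so that the palladacycle displaces iodide and the double inversion erodes the trans selectivity;
- β-hydride elimination from the palladium alkoxide may outrun C–O bond formation.

Fallback, known chemistry only, setting out from 1 and coming back at 6: C3 is set by a Noyori transfer hydrogenation under dynamic kinetic resolution, and ring C is closed through O1–C2 instead. Compound 1 is lithiated (n-BuLi, THF, −78 °C) to (3,4,5-trimethoxyphenyl)lithium F1, which is acylated with N-methoxy-N-methylpropanamide (Weinreb ketone synthesis) to 1-(3,4,5-trimethoxyphenyl)propan-1-one F2. Ring A is made from commercial 4-chloro-2-methoxyphenol by ortho bromination (NBS, MeCN, 0 °C) to 2-bromo-4-chloro-6-methoxyphenol F3 and protection (MOMCl, i-Pr2NEt, CH2Cl2) to 1-bromo-5-chloro-3-methoxy-2-(methoxymethoxy)benzene F4. Palladium-catalysed α-arylation of F2 with F4 (Pd2(dba)3, Xantphos, NaOt-Bu, toluene, 80 °C; the C–Br bond reacts, the C–Cl bond stays) should give racemic 2-[5-chloro-3-methoxy-2-(methoxymethoxy)phenyl]-1-(3,4,5-trimethoxyphenyl)propan-1-one F5, whose α-centre is configurationally labile. Transfer hydrogenation with RuCl(p-cymene)[(R,R)-TsDPEN] and HCO2H/Et3N is expected to reduce the equilibrating ketone with Felkin–Anh-type selectivity to (1R,2R)-2-[5-chloro-3-methoxy-2-(methoxymethoxy)phenyl]-1-(3,4,5-trimethoxyphenyl)propan-1-ol F6, which fixes C3 of the target. Methanolic HCl then removes the MOM group to give (1R,2R)-2-(5-chloro-2-hydroxy-3-methoxyphenyl)-1-(3,4,5-trimethoxyphenyl)propan-1-ol F7. Under the same acid the trimethoxybenzylic alcohol ionises and the phenol should close ring C on the face opposite to the C3 methyl group, giving trans compound 6, where the main route resumes.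

2. Step 2.
What may go wrong: leakage from the cis to the trans epoxide through the stepwise radical course of oxygen transfer, incomplete facial selectivity with this electron-rich arene, and acid-induced opening of the epoxide during isolation. Any trans epoxide would end up as the cis-dihydrobenzofuran.

Fallback, setting out from 1 and coming back at 4: both centres are traced to the chiral pool through a chlorohydrin. Compound 1 is converted with magnesium in THF into (3,4,5-trimethoxyphenyl)magnesium bromide F8, which is added at −78 °C to commercial (S)-2-chloropropanoyl chloride in the presence of CuI (10 mol%) to give (S)-2-chloro-1-(3,4,5-trimethoxyphenyl)propan-1-one F9. Luche reduction (NaBH4, CeCl3·7H2O, MeOH, −78 °C) should follow the Felkin–Anh/Cornforth course, with hydride entering anti to chlorine, and give mainly (1S,2S)-2-chloro-1-(3,4,5-trimethoxyphenyl)propan-1-ol F10; the minor diastereomer, which would lead to the trans epoxide, is removed by chromatography. K2CO3 in MeOH then closes the ring by intramolecular SN2 displacement with inversion at the chlorine-bearing carbon, which should give cis epoxide 4.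

3. Step 1.
What may go wrong: partial Z to E isomerisation during the coupling, and protodeboronation of the alkenylboronic acid before transmetalation.

Fallback, setting out from 1 and coming back at 3: the Z geometry is made by syn addition of hydrogen. Sonogashira coupling of 1 with propyne (PdCl2(PPh3)2, CuI, Et3N, THF, 50 °C, sealed vessel) should give 1,2,3-trimethoxy-5-(prop-1-yn-1-yl)benzene F11. Semihydrogenation over Lindlar catalyst (Pd on CaCO3 poisoned with Pb(OAc)2, quinoline, H2 at 1 atm, EtOAc) should then deliver Z-alkene 3.

Further compounds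
F1 | step 3 | (3,4,5-trimethoxyphenyl)lithium | [Li]c1cc(OC)c(OC)c(OC)c1
F2 | step 3 | 1-(3,4,5-trimethoxyphenyl)propan-1-one | CCC(=O)c1cc(OC)c(OC)c(OC)c1
F3 | step 3 | 2-bromo-4-chloro-6-methoxyphenol | COc1cc(Cl)cc(Br)c1O
F4 | step 3 | 1-bromo-5-chloro-3-methoxy-2-(methoxymethoxy)benzene | COCOc1c(Br)cc(Cl)cc1OC
F5 | step 3 | rac-2-[5-chloro-3-methoxy-2-(methoxymethoxy)phenyl]-1-(3,4,5-trimethoxyphenyl)propan-1-one | CC(C(=O)c1cc(OC)c(OC)c(OC)c1)c1cc(Cl)cc(OC)c1OCOC
F6 | step 3 | (1R,2R)-2-[5-chloro-3-methoxy-2-(methoxymethoxy)phenyl]-1-(3,4,5-trimethoxyphenyl)propan-1-ol | C[C@@H]([C@@H](O)c1cc(OC)c(OC)c(OC)c1)c1cc(Cl)cc(OC)c1OCOC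
F7 | step 3 | (1R,2R)-2-(5-chloro-2-hydroxy-3-methoxyphenyl)-1-(3,4,5-trimethoxyphenyl)propan-1-ol | C[C@@H]([C@@H](O)c1cc(OC)c(OC)c(OC)c1)c1cc(Cl)cc(OC)c1O
F8 | step 2 | (3,4,5-trimethoxyphenyl)magnesium bromide | Br[Mg]c1cc(OC)c(OC)c(OC)c1
F9 | step 2 | (S)-2-chloro-1-(3,4,5-trimethoxyphenyl)propan-1-one | C[C@H](Cl)C(=O)c1cc(OC)c(OC)c(OC)c1
F10 | step 2 | (1S,2S)-2-chloro-1-(3,4,5-trimethoxyphenyl)propan-1-ol | C[C@H](Cl)[C@@H](O)c1cc(OC)c(OC)c(OC)c1
F11 | step 1 | 1,2,3-trimethoxy-5-(prop-1-yn-1-yl)benzene | CC#Cc1cc(OC)c(OC)c(OC)c1
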